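**Plan**

- Target: (−)-epicatechin 3-O-gallate-(4β→8)-(−)-epicatechin 3-O-gallate-(4β→6)-(+)-catechin; the top and bottom flavan units come from the natural flavanols and the middle unit is built.
- Cuts: (a) C4(top)–C8(middle); (b) both bonds at C4 of the middle unit, C4–C4a (ring C) and C4–C6(bottom), back to one aldehyde carbon; (c) the O1–C2 aryl ether, back to 3,5-bis(benzyloxy)phenol and an epoxy alcohol.
- Forward: epoxide opening by the phenol, Mitsunobu galloylation and oxidation give ArO–CH(Ar')–CH(O-galloyl)–CHO; one Lewis-acid cascade then closes ring C of the middle unit (the last ring) and attaches the catechin unit; the top unit is coupled at C8 as a C8-bromo-capped C4 ether; one hydrogenolysis removes all benzyl groups and both bromines.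
- Enabling feature: ring A of the middle unit is a phloroglucinol triether, so its carbon ortho to O1 (the future C4a) is nucleophilic enough to attack the aldehyde, and O1, O5 and O7 stabilise the resulting C4 cation for capture by C6 of 8-bromocatechin.
- Stereochemistry: C2 and C3 of the middle unit come from a Sharpless epoxidation followed by two SN2 inversions; both C4 centres arise by attack anti to the neighbouring axial 3-O-galloyl group; all other centres come from (+)-catechin and (−)-epicatechin.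

Key step: step 11

Assumption: the three benzylated building blocks and the two natural flavanols are purchased, and the acid-sensitive epoxy alcohol and the α-acyloxy aldehyde are used directly without storage.

Step 1
Reactants: 1 3,4-bis(benzyloxy)benzaldehyde
Product: 2 ethyl (2E)-3-[3,4-bis(benzyloxy)phenyl]prop-2-enoate
Conditions: (EtO)2P(O)CH2CO2Et, NaH, THF, 0 °C → rt
Reagents that add atoms: triethyl phosphonoacetate, CCOC(=O)CP(=O)(OCC)OCC
Why: Horner–Wadsworth–Emmons olefination of an aromatic aldehyde with a stabilised phosphonate should give the (E)-cinnamate.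

Step 2
Reactants: 2 ethyl (2E)-3-[3,4-bis(benzyloxy)phenyl]prop-2-enoate
Product: 3 (2E)-3-[3,4-bis(benzyloxy)phenyl]prop-2-en-1-ol
Conditions: iBu2AlH (2.2 equiv), CH2Cl2, −78 → 0 °C
Reagents that add atoms: none
Why: 1,2-reduction of the unsaturated ester by the aluminium hydride should give the allylic alcohol without touching the benzyl ethers or the alkene.

Step 3
Reactants: 3 (2E)-3-[3,4-bis(benzyloxy)phenyl]prop-2-en-1-ol
Product: 4 [(2S,3S)-3-[3,4-bis(benzyloxy)phenyl]oxiran-2-yl]methanol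
Conditions: Ti(OiPr)4 (5 mol %), L-(+)-diethyl tartrate (7 mol %), t-BuOOH, 4 Å MS, CH2Cl2, −20 °C
Reagents that add atoms: tert-butyl hydroperoxide, CC(C)(C)OO
Why: Sharpless asymmetric epoxidation of an (E)-allylic alcohol with the L-(+)-tartrate ligand should deliver oxygen to the face that gives the (2S,3S)-trans-epoxide, which fixes the two carbons that become C2 and C3 of the middle unit.

Step 4
Reactants: 4 [(2S,3S)-3-[3,4-bis(benzyloxy)phenyl]oxiran-2-yl]methanol; 5 3,5-bis(benzyloxy)phenol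
Product: 6 (2S,3R)-3-[3,5-bis(benzyloxy)phenoxy]-3-[3,4-bis(benzyloxy)phenyl]propane-1,2-diol
Conditions: 5 (1.3 equiv), Cs2CO3 (0.3 equiv), DMF, 60 °C
Reagents that add atoms: none
Why: phenoxide opening of a 3-aryl-2,3-epoxy alcohol should occur by SN2 attack at the benzylic carbon (C2 is deactivated by the hydroxymethyl group) with inversion, which forms the O1–C2 aryl ether with the R configuration and an erythro diol.

Step 5
Reactants: 6 (2S,3R)-3-[3,5-bis(benzyloxy)phenoxy]-3-[3,4-bis(benzyloxy)phenyl]propane-1,2-diol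
Product: 7 (2S,3R)-3-[3,5-bis(benzyloxy)phenoxy]-3-[3,4-bis(benzyloxy)phenyl]-1-[(tert-butyldimethylsilyl)oxy]propan-2-ol
Conditions: TBSCl (1.05 equiv), imidazole, CH2Cl2, 0 °C
Reagents that add atoms: tert-butyldimethylsilyl chloride, CC(C)(C)[Si](C)(C)Cl
Why: silylation should be selective for the primary hydroxyl over the hindered secondary one.

Step 6
Reactants: 7 (2S,3R)-3-[3,5-bis(benzyloxy)phenoxy]-3-[3,4-bis(benzyloxy)phenyl]-1-[(tert-butyldimethylsilyl)oxy]propan-2-ol; 8 3,4,5-tris(benzyloxy)benzoic acid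
Product: 9 (1R,2R)-1-[3,5-bis(benzyloxy)phenoxy]-1-[3,4-bis(benzyloxy)phenyl]-3-[(tert-butyldimethylsilyl)oxy]propan-2-yl 3,4,5-tris(benzyloxy)benzoate
Conditions: 8, PPh3, DIAD, THF, 0 °C → rt
Reagents that add atoms: none
Why: Mitsunobu esterification should install the protected gallate with SN2 inversion at the carbinol carbon, which turns the erythro into the threo relationship that corresponds to the 2,3-cis (epicatechin) pattern.

Step 7
Reactants: 9 (1R,2R)-1-[3,5-bis(benzyloxy)phenoxy]-1-[3,4-bis(benzyloxy)phenyl]-3-[(tert-butyldimethylsilyl)oxy]propan-2-yl 3,4,5-tris(benzyloxy)benzoate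
Product: 10 (1R,2R)-1-[3,5-bis(benzyloxy)phenoxy]-1-[3,4-bis(benzyloxy)phenyl]-3-hydroxypropan-2-yl 3,4,5-tris(benzyloxy)benzoate
Conditions: HF·pyridine, pyridine, THF, 0 °C → rt
Reagents that add atoms: none
Why: buffered fluoride desilylation should free the primary alcohol under weakly acidic conditions that do not promote migration of the neighbouring ester.

Step 8
Reactants: 10 (1R,2R)-1-[3,5-bis(benzyloxy)phenoxy]-1-[3,4-bis(benzyloxy)phenyl]-3-hydroxypropan-2-yl 3,4,5-tris(benzyloxy)benzoate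
Product: 11 (1R,2S)-1-[3,5-bis(benzyloxy)phenoxy]-1-[3,4-bis(benzyloxy)phenyl]-3-oxopropan-2-yl 3,4,5-tris(benzyloxy)benzoate
Conditions: Dess–Martin periodinane, CH2Cl2, 0 °C → rt; crude aldehyde used at once
Reagents that add atoms: none
Why: Dess–Martin oxidation is base-free, so the α-acyloxy aldehyde should form without epimerisation or β-elimination of the aryloxide (the descriptor at the ester-bearing carbon changes only because the priorities change).

Step 9
Reactants: 12 (+)-catechin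
Product: 13 5,7,3',4'-tetra-O-benzyl-(+)-catechin
Conditions: BnBr (4.4 equiv), K2CO3, DMF, 0 °C → rt
Reagents that add atoms: benzyl bromide, BrCc1ccccc1
Why: Williamson etherification under carbonate should benzylate the four acidic phenols and leave the aliphatic 3-OH free.

Step 10
Reactants: 13 5,7,3',4'-tetra-O-benzyl-(+)-catechin
Product: 14 8-bromo-5,7,3',4'-tetra-O-benzyl-(+)-catechin
Conditions: NBS (1.0 equiv), CH2Cl2, −78 → 0 °C
Reagents that add atoms: N-bromosuccinimide, O=C1CCC(=O)N1Br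
Why: electrophilic aromatic bromination of a 5,7-dialkoxyflavan should go to C8, the most reactive position of ring A, which blocks it and leaves C6 as the only nucleophilic site.

Step 11
Reactants: 11 (1R,2S)-1-[3,5-bis(benzyloxy)phenoxy]-1-[3,4-bis(benzyloxy)phenyl]-3-oxopropan-2-yl 3,4,5-tris(benzyloxy)benzoate; 14 8-bromo-5,7,3',4'-tetra-O-benzyl-(+)-catechin
Product: 17 5,7,3',4'-tetra-O-benzyl-3-O-[3,4,5-tris(benzyloxy)benzoyl]-(−)-epicatechin-(4β→6)-8-bromo-5,7,3',4'-tetra-O-benzyl-(+)-catechin, via flavan-4-ol 15 (not isolated), via C4 benzylic cation 16 (not isolated)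
Conditions: 14 (3 equiv), Sc(OTf)3 (0.2 equiv), 4 Å MS, CH2Cl2, −40 → 0 °C
Reagents that add atoms: none
Why: Proposed new method: Sc(OTf)3 should activate the aldehyde of 11 for an intramolecular Friedel–Crafts hydroxyalkylation by the ring-A carbon ortho to the ether oxygen (activated by O1 and the two benzyloxy groups), which closes ring C as a six-membered ring in the 6-exo-trig mode at the carbonyl carbon and gives flavan-4-ol 15; this should ionise to the cation 16, stabilised by O1, O5 and O7, which C6 of 14 captures. The closest known reaction types are the acid-mediated cyclisation of 3-aryloxypropanals to chroman-4-ols and the Lewis-acid condensation of 4-oxygenated flavan-3-yl esters with flavan nucleophiles. C2 and C3 are carried through unchanged from 11, and the carbinol centre of 15 is erased on ionisation, so its configuration is of no consequence. The new C4 centre is controlled by the axial 3-O-galloyl group, whose carbonyl bridges the cation on the α face as a cis-fused acyloxonium ion and shields that face, so the arene should enter from the β face and give the 3,4-trans (4β) product. The step needs ring closure to outrun intermolecular attack on the aldehyde (the reverse order would lead to the same constitution), attack through C6 and not C8 of the catechin, and no chain growth: the six-membered transition state, the C8 bromine and the threefold excess of 14 should secure these in turn.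

Step 12
Reactants: 18 (−)-epicatechin
Product: 19 5,7,3',4'-tetra-O-benzyl-(−)-epicatechin
Conditions: BnBr (4.4 equiv), K2CO3, DMF, 0 °C → rt
Reagents that add atoms: benzyl bromide, BrCc1ccccc1
Why: the same phenol-selective Williamson benzylation as in step 9 should leave the axial 3-OH free.

Step 13
Reactants: 19 5,7,3',4'-tetra-O-benzyl-(−)-epicatechin
Product: 20 8-bromo-5,7,3',4'-tetra-O-benzyl-(−)-epicatechin
Conditions: NBS (1.0 equiv), CH2Cl2, −78 → 0 °C
Reagents that add atoms: N-bromosuccinimide, O=C1CCC(=O)N1Br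
Why: electrophilic aromatic bromination should go to C8 of ring A as in step 10, which caps the position through which the electrophile made from this unit could otherwise condense with itself.

Step 14
Reactants: 20 8-bromo-5,7,3',4'-tetra-O-benzyl-(−)-epicatechin
Product: 21 8-bromo-5,7,3',4'-tetra-O-benzyl-4β-(2-ethoxyethoxy)-(−)-epicatechin
Conditions: DDQ (2 equiv), 2-ethoxyethanol, CH2Cl2, rt
Reagents that add atoms: 2-ethoxyethanol, CCOCCO
Why: DDQ oxidation (hydride abstraction) of the benzylic C4–H, still activated by O1, O5 and O7 despite the C8 bromine, in the presence of the alcohol should give the C4 ether, with the alcohol entering trans to the axial 3-OH (4β).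

Step 15
Reactants: 21 8-bromo-5,7,3',4'-tetra-O-benzyl-4β-(2-ethoxyethoxy)-(−)-epicatechin; 8 3,4,5-tris(benzyloxy)benzoic acid
Product: 22 8-bromo-5,7,3',4'-tetra-O-benzyl-4β-(2-ethoxyethoxy)-(−)-epicatechin 3-O-[3,4,5-tris(benzyloxy)benzoate]
Conditions: 8, DCC, DMAP (cat.), CH2Cl2, rt
Reagents that add atoms: none
Why: Steglich esterification should acylate the secondary 3-OH with retention, since no bond to the stereocentre is broken.

Step 16
Reactants: 22 8-bromo-5,7,3',4'-tetra-O-benzyl-4β-(2-ethoxyethoxy)-(−)-epicatechin 3-O-[3,4,5-tris(benzyloxy)benzoate]; 17 5,7,3',4'-tetra-O-benzyl-3-O-[3,4,5-tris(benzyloxy)benzoyl]-(−)-epicatechin-(4β→6)-8-bromo-5,7,3',4'-tetra-O-benzyl-(+)-catechin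
Product: 24 8-bromo-5,7,3',4'-tetra-O-benzyl-3-O-[3,4,5-tris(benzyloxy)benzoyl]-(−)-epicatechin-(4β→8)-5,7,3',4'-tetra-O-benzyl-3-O-[3,4,5-tris(benzyloxy)benzoyl]-(−)-epicatechin-(4β→6)-8-bromo-5,7,3',4'-tetra-O-benzyl-(+)-catechin, via 8-bromo C4 benzylic cation 23 (not isolated)
Conditions: 17 (1.2 equiv), TMSOTf (0.3 equiv), CH2Cl2, −78 → −40 °C, then Et3N
Reagents that add atoms: none
Why: in this Lewis-acid Friedel–Crafts interflavan coupling TMSOTf should ionise the C4 ether of 22 to the bromine-capped cation 23, which cannot be attacked at its own C8 and which C8 of the middle unit of 17 (the most nucleophilic free ring-A position, the bottom unit being substituted at C6 and C8) should capture from the β face, anti to the participating 3-O-galloyl group, to set the 4β centre of the top unit.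

Step 17
Reactants: 24 the protected dibromo trimer of step 16
Product: 25 (−)-epicatechin 3-O-gallate-(4β→8)-(−)-epicatechin 3-O-gallate-(4β→6)-(+)-catechin
Conditions: H2 (1 atm), Pd(OH)2/C, Et3N (2.4 equiv), THF/MeOH/H2O, rt
Reagents that add atoms: none
Why: catalytic hydrogenolysis should cleave the eighteen benzyl ethers and both aryl C–Br bonds under near-neutral conditions (Et3N takes up HBr) that leave the gallate esters, the interflavan bonds and all stereocentres untouched.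

**Compound list**

1 | 3,4-bis(benzyloxy)benzaldehyde | O=Cc1ccc(OCc2ccccc2)c(OCc2ccccc2)c1 | starting material
2 | ethyl (2E)-3-[3,4-bis(benzyloxy)phenyl]prop-2-enoate | CCOC(=O)/C=C/c1ccc(OCc2ccccc2)c(OCc2ccccc2)c1 | intermediate
3 | (2E)-3-[3,4-bis(benzyloxy)phenyl]prop-2-en-1-ol | OC/C=C/c1ccc(OCc2ccccc2)c(OCc2ccccc2)c1 | intermediate
4 | [(2S,3S)-3-[3,4-bis(benzyloxy)phenyl]oxiran-2-yl]methanol (trans-epoxy alcohol) | OC[C@@H]1O[C@H]1c1ccc(OCc2ccccc2)c(OCc2ccccc2)c1 | intermediate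
5 | 3,5-bis(benzyloxy)phenol | Oc1cc(OCc2ccccc2)cc(OCc2ccccc2)c1 | starting material
6 | (2S,3R)-3-[3,5-bis(benzyloxy)phenoxy]-3-[3,4-bis(benzyloxy)phenyl]propane-1,2-diol (erythro) | c1c(OCc2ccccc2)cc(OCc2ccccc2)cc1O[C@H](c1ccc(OCc2ccccc2)c(OCc2ccccc2)c1)[C@@H](O)CO | intermediate
7 | (2S,3R)-3-[3,5-bis(benzyloxy)phenoxy]-3-[3,4-bis(benzyloxy)phenyl]-1-[(tert-butyldimethylsilyl)oxy]propan-2-ol | c1c(OCc2ccccc2)cc(OCc2ccccc2)cc1O[C@H](c1ccc(OCc2ccccc2)c(OCc2ccccc2)c1)[C@@H](O)CO[Si](C)(C)C(C)(C)C | intermediate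
8 | 3,4,5-tris(benzyloxy)benzoic acid | OC(=O)c1cc(OCc2ccccc2)c(OCc2ccccc2)c(OCc2ccccc2)c1 | starting material
9 | (1R,2R)-1-[3,5-bis(benzyloxy)phenoxy]-1-[3,4-bis(benzyloxy)phenyl]-3-[(tert-butyldimethylsilyl)oxy]propan-2-yl 3,4,5-tris(benzyloxy)benzoate (threo) | c1c(OCc2ccccc2)cc(OCc2ccccc2)cc1O[C@H](c1ccc(OCc2ccccc2)c(OCc2ccccc2)c1)[C@H](OC(=O)c1cc(OCc2ccccc2)c(OCc2ccccc2)c(OCc2ccccc2)c1)CO[Si](C)(C)C(C)(C)C | intermediate
10 | (1R,2R)-1-[3,5-bis(benzyloxy)phenoxy]-1-[3,4-bis(benzyloxy)phenyl]-3-hydroxypropan-2-yl 3,4,5-tris(benzyloxy)benzoate | c1c(OCc2ccccc2)cc(OCc2ccccc2)cc1O[C@H](c1ccc(OCc2ccccc2)c(OCc2ccccc2)c1)[C@H](OC(=O)c1cc(OCc2ccccc2)c(OCc2ccccc2)c(OCc2ccccc2)c1)CO | intermediate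
11 | (1R,2S)-1-[3,5-bis(benzyloxy)phenoxy]-1-[3,4-bis(benzyloxy)phenyl]-3-oxopropan-2-yl 3,4,5-tris(benzyloxy)benzoate | c1c(OCc2ccccc2)cc(OCc2ccccc2)cc1O[C@H](c1ccc(OCc2ccccc2)c(OCc2ccccc2)c1)[C@H](OC(=O)c1cc(OCc2ccccc2)c(OCc2ccccc2)c(OCc2ccccc2)c1)C=O | intermediate
12 | (+)-catechin | O[C@H]1Cc2c(O)cc(O)cc2O[C@@H]1c1ccc(O)c(O)c1 | starting material
13 | 5,7,3',4'-tetra-O-benzyl-(+)-catechin | O[C@H]1Cc2c(OCc3ccccc3)cc(OCc3ccccc3)cc2O[C@@H]1c1ccc(OCc2ccccc2)c(OCc2ccccc2)c1 | intermediate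
14 | 8-bromo-5,7,3',4'-tetra-O-benzyl-(+)-catechin | O[C@H]1Cc2c(OCc3ccccc3)cc(OCc3ccccc3)c(Br)c2O[C@@H]1c1ccc(OCc2ccccc2)c(OCc2ccccc2)c1 | intermediate
15 | 5,7,3',4'-tetra-O-benzyl-4-hydroxy-(−)-epicatechin 3-O-[3,4,5-tris(benzyloxy)benzoate] (both C4 epimers) | c1c(OCc5ccccc5)cc(OCc5ccccc5)c2c1O[C@H](c3ccc(OCc5ccccc5)c(OCc5ccccc5)c3)[C@H](OC(=O)c3cc(OCc5ccccc5)c(OCc5ccccc5)c(OCc5ccccc5)c3)C2O | intermediate
16 | C4 benzylic cation of 5,7,3',4'-tetra-O-benzyl-(−)-epicatechin 3-O-[3,4,5-tris(benzyloxy)benzoate] (drawn open; bridged by the ester carbonyl) | c1c(OCc5ccccc5)cc(OCc5ccccc5)c2c1O[C@H](c3ccc(OCc5ccccc5)c(OCc5ccccc5)c3)[C@H](OC(=O)c3cc(OCc5ccccc5)c(OCc5ccccc5)c(OCc5ccccc5)c3)[CH+]2 | intermediate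
17 | 5,7,3',4'-tetra-O-benzyl-3-O-[3,4,5-tris(benzyloxy)benzoyl]-(−)-epicatechin-(4β→6)-8-bromo-5,7,3',4'-tetra-O-benzyl-(+)-catechin | c1c(OCc5ccccc5)cc(OCc5ccccc5)c2c1O[C@H](c3ccc(OCc5ccccc5)c(OCc5ccccc5)c3)[C@H](OC(=O)c3cc(OCc5ccccc5)c(OCc5ccccc5)c(OCc5ccccc5)c3)[C@H]2c3c(OCc5ccccc5)c(Br)c4c(c3OCc5ccccc5)C[C@H](O)[C@@H](c3ccc(OCc5ccccc5)c(OCc5ccccc5)c3)O4 | intermediate
18 | (−)-epicatechin | O[C@@H]1Cc2c(O)cc(O)cc2O[C@@H]1c1ccc(O)c(O)c1 | starting material
19 | 5,7,3',4'-tetra-O-benzyl-(−)-epicatechin | O[C@@H]1Cc2c(OCc3ccccc3)cc(OCc3ccccc3)cc2O[C@@H]1c1ccc(OCc2ccccc2)c(OCc2ccccc2)c1 | intermediate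
20 | 8-bromo-5,7,3',4'-tetra-O-benzyl-(−)-epicatechin | O[C@@H]1Cc2c(OCc3ccccc3)cc(OCc3ccccc3)c(Br)c2O[C@@H]1c1ccc(OCc2ccccc2)c(OCc2ccccc2)c1 | intermediate
21 | 8-bromo-5,7,3',4'-tetra-O-benzyl-4β-(2-ethoxyethoxy)-(−)-epicatechin | O[C@@H]1[C@@H](OCCOCC)c2c(OCc3ccccc3)cc(OCc3ccccc3)c(Br)c2O[C@@H]1c1ccc(OCc2ccccc2)c(OCc2ccccc2)c1 | intermediate
22 | 8-bromo-5,7,3',4'-tetra-O-benzyl-4β-(2-ethoxyethoxy)-(−)-epicatechin 3-O-[3,4,5-tris(benzyloxy)benzoate] | O=C(O[C@@H]1[C@@H](OCCOCC)c2c(OCc3ccccc3)cc(OCc3ccccc3)c(Br)c2O[C@@H]1c1ccc(OCc2ccccc2)c(OCc2ccccc2)c1)c1cc(OCc2ccccc2)c(OCc2ccccc2)c(OCc2ccccc2)c1 | intermediate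
23 | C4 benzylic cation of 8-bromo-5,7,3',4'-tetra-O-benzyl-(−)-epicatechin 3-O-[3,4,5-tris(benzyloxy)benzoate] (drawn open; bridged by the ester carbonyl) | O=C(O[C@@H]1[CH+]c2c(OCc3ccccc3)cc(OCc3ccccc3)c(Br)c2O[C@@H]1c1ccc(OCc2ccccc2)c(OCc2ccccc2)c1)c1cc(OCc2ccccc2)c(OCc2ccccc2)c(OCc2ccccc2)c1 | intermediate
24 | protected trimer: the (4β→8) adduct of the bromine-capped top-unit gallate with 17 (eighteen benzyl ethers, bromine at C8 of the top unit and at C8 of the catechin unit) | O=C(O[C@@H]1[C@@H](c2c(OCc9ccccc9)cc(OCc9ccccc9)c3c2O[C@H](c6ccc(OCc9ccccc9)c(OCc9ccccc9)c6)[C@H](OC(=O)c6cc(OCc9ccccc9)c(OCc9ccccc9)c(OCc9ccccc9)c6)[C@H]3c4c(OCc9ccccc9)c(Br)c5c(c4OCc9ccccc9)C[C@H](O)[C@@H](c6ccc(OCc9ccccc9)c(OCc9ccccc9)c6)O5)c2c(OCc9ccccc9)cc(OCc9ccccc9)c(Br)c2O[C@@H]1c6ccc(OCc9ccccc9)c(OCc9ccccc9)c6)c6cc(OCc9ccccc9)c(OCc9ccccc9)c(OCc9ccccc9)c6 | intermediate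
25 | (−)-epicatechin 3-O-gallate-(4β→8)-(−)-epicatechin 3-O-gallate-(4β→6)-(+)-catechin | O=C(O[C@@H]1[C@@H](c2c(O)cc(O)c3c2O[C@H](c2ccc(O)c(O)c2)[C@H](OC(=O)c2cc(O)c(O)c(O)c2)[C@H]3c2c(O)cc3c(c2O)C[C@H](O)[C@@H](c2ccc(O)c(O)c2)O3)c2c(O)cc(O)cc2O[C@@H]1c1ccc(O)c(O)c1)c1cc(O)c(O)c(O)c1 | target

**Totals**

Total step count: 17. Longest linear sequence: 11 steps (steps 1–8, 11, 16, 17).

**Steps most likely to fail**

Step 11 (Proposed new method). The aldehyde may enolise and lose the aryloxide before it cyclises. Intermolecular condensation and chain growth may outrun ring closure. Facial control at C4 may be incomplete. Fallback by known chemistry: the middle unit is taken from natural (−)-epicatechin instead of being built. The fallback sets out from 19 and 14 and comes back to the route at 17. DDQ oxidation of 19 in the presence of 2-ethoxyethanol in CH2Cl2 should give 5,7,3',4'-tetra-O-benzyl-4β-(2-ethoxyethoxy)-(−)-epicatechin F1. Esterification with 8 (DCC, DMAP) should give 5,7,3',4'-tetra-O-benzyl-4β-(2-ethoxyethoxy)-(−)-epicatechin 3-O-[3,4,5-tris(benzyloxy)benzoate] F2, which keeps C8 free for the later coupling. Condensation of F2 with an excess of 14 under TMSOTf in CH2Cl2 at −78 °C is the established Lewis-acid interflavan coupling. The C8 bromine of 14 again directs the attack to C6 and the 3-O-galloyl group directs it to the β face, which gives 17.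

Step 6. The oxyphosphonium ion at the hindered carbinol may eliminate, may be opened with participation of the neighbouring electron-rich aryl or aryloxy group (retention or migration), or may not form at all. Fallback: the threo relationship is set by alkene geometry, so no inversion is needed. The fallback sets out from 1 and comes back to the route at 9. Still–Gennari olefination with methyl bis(2,2,2-trifluoroethyl)phosphonoacetate, KN(SiMe3)2 and 18-crown-6 in THF at −78 °C should give methyl (2Z)-3-[3,4-bis(benzyloxy)phenyl]prop-2-enoate F3. Reduction with iBu2AlH should give (2Z)-3-[3,4-bis(benzyloxy)phenyl]prop-2-en-1-ol F4. Sharpless epoxidation with D-(−)-diethyl tartrate should give the cis-epoxy alcohol [(2R,3S)-3-[3,4-bis(benzyloxy)phenyl]oxiran-2-yl]methanol F5. Opening with 5 under the conditions of step 4 (inversion at the benzylic carbon) should give the threo diol (2R,3R)-3-[3,5-bis(benzyloxy)phenoxy]-3-[3,4-bis(benzyloxy)phenyl]propane-1,2-diol F6. Primary silylation with TBSCl and imidazole should give (2R,3R)-3-[3,5-bis(benzyloxy)phenoxy]-3-[3,4-bis(benzyloxy)phenyl]-1-[(tert-butyldimethylsilyl)oxy]propan-2-ol F7. Esterification with 8 (DCC, DMAP, retention) gives 9.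

Step 16. Capture of the cation by the hindered C8 of the dimer may be too slow, so that the cation is lost by elimination to the flav-3-ene or by attack at C6. The acid set free from the triflate may also re-ionise the C4–C6 interflavan bond of 17 and scramble the units. Fallback: the leaving group and the mode of activation are changed from a hard-acid-labile ether to a sulfide ionised by a thiophilic metal salt under buffered conditions. The fallback sets out from 22 and 17 and comes back to the route at 24. Exchange of the C4 ether of 22 with benzyl mercaptan and catalytic BF3·OEt2 in CH2Cl2 at −78 → −20 °C should give 8-bromo-5,7,3',4'-tetra-O-benzyl-4β-(benzylsulfanyl)-(−)-epicatechin 3-O-[3,4,5-tris(benzyloxy)benzoate] F8. Treatment of F8 and 17 with AgOTf and 2,6-di-tert-butyl-4-methylpyridine in CH2Cl2/THF at 0 °C should ionise only the C–S bond and give 24.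

**Further compounds**

F1 | step 11 | 5,7,3',4'-tetra-O-benzyl-4β-(2-ethoxyethoxy)-(−)-epicatechin | O[C@@H]1[C@@H](OCCOCC)c2c(OCc3ccccc3)cc(OCc3ccccc3)cc2O[C@@H]1c1ccc(OCc2ccccc2)c(OCc2ccccc2)c1
F2 | step 11 | 5,7,3',4'-tetra-O-benzyl-4β-(2-ethoxyethoxy)-(−)-epicatechin 3-O-[3,4,5-tris(benzyloxy)benzoate] | O=C(O[C@@H]1[C@@H](OCCOCC)c2c(OCc3ccccc3)cc(OCc3ccccc3)cc2O[C@@H]1c1ccc(OCc2ccccc2)c(OCc2ccccc2)c1)c1cc(OCc2ccccc2)c(OCc2ccccc2)c(OCc2ccccc2)c1
F3 | step 6 | methyl (2Z)-3-[3,4-bis(benzyloxy)phenyl]prop-2-enoate | COC(=O)/C=C\c1ccc(OCc2ccccc2)c(OCc2ccccc2)c1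
F4 | step 6 | (2Z)-3-[3,4-bis(benzyloxy)phenyl]prop-2-en-1-ol | OC/C=C\c1ccc(OCc2ccccc2)c(OCc2ccccc2)c1
F5 | step 6 | [(2R,3S)-3-[3,4-bis(benzyloxy)phenyl]oxiran-2-yl]methanol | OC[C@H]1O[C@H]1c1ccc(OCc2ccccc2)c(OCc2ccccc2)c1
F6 | step 6 | (2R,3R)-3-[3,5-bis(benzyloxy)phenoxy]-3-[3,4-bis(benzyloxy)phenyl]propane-1,2-diol | c1c(OCc2ccccc2)cc(OCc2ccccc2)cc1O[C@H](c1ccc(OCc2ccccc2)c(OCc2ccccc2)c1)[C@H](O)CO
F7 | step 6 | (2R,3R)-3-[3,5-bis(benzyloxy)phenoxy]-3-[3,4-bis(benzyloxy)phenyl]-1-[(tert-butyldimethylsilyl)oxy]propan-2-ol | c1c(OCc2ccccc2)cc(OCc2ccccc2)cc1O[C@H](c1ccc(OCc2ccccc2)c(OCc2ccccc2)c1)[C@H](O)CO[Si](C)(C)C(C)(C)C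
F8 | step 16 | 8-bromo-5,7,3',4'-tetra-O-benzyl-4β-(benzylsulfanyl)-(−)-epicatechin 3-O-[3,4,5-tris(benzyloxy)benzoate] | O=C(O[C@@H]1[C@@H](SCc2ccccc2)c2c(OCc3ccccc3)cc(OCc3ccccc3)c(Br)c2O[C@@H]1c1ccc(OCc2ccccc2)c(OCc2ccccc2)c1)c1cc(OCc2ccccc2)c(OCc2ccccc2)c(OCc2ccccc2)c1
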